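**Retrosynthetic overview**

1. Azulene numbering is used: C1 and C2 are the oxirane carbons (CH3 on C2), then C3, C3a, C4 (i-Pr), C5 (O-acyl), C6, C7 (CH3, OH), C8, C8a. β is the face of the isopropyl group. The i-Pr-bearing carbon is S in every chiral compound.
2. End game: the C5 ester comes from Mitsunobu inversion of a 5β-alcohol with unprotected 4-hydroxybenzoic acid. The 1β,2β-oxirane comes from reagent-controlled epoxidation of C1=C2. C7–OH comes from 5β-OH-directed epoxidation of C6=C7, then hydride opening at C6.
3. The five-membered ring is formed second, by ring-closing metathesis (C1=C2) of a C8a-vinyl and a C3a-methallyl group. Both are grown on the enal C1HO–C8a=C3a by 1,4-addition anti to i-Pr, equilibration and Wittig reaction.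
4. The seven-membered ring is formed first. Bonds C8–C8a and C4–C5 are made in one operation from triazole 3 (C1, C8a, C3a, C4, i-Pr) and dienyl acetate 5 (C8, C7, C6, C5). The operation is rhodium-carbene cyclopropanation followed by divinylcyclopropane rearrangement, a formal (4+3) cycloaddition that sets C4 and C5 under catalyst control.
5. Enabling feature: in the seven-membered ring the run C8H2–C7(CH3)(OH)–C6H2–C5H(O) is a hydrated 1-oxy-3-methylbuta-1,3-diene. The other three ring atoms C8a–C3a–C4 are an allyl unit whose end C8a bears C1, a carbon of the five-membered ring that can serve as an imine/formyl acceptor. Together they are the retron of a donor/acceptor vinylcarbene plus a diene.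

Key step: step 4

Assumption: Rh2(S-NTTL)4 is taken to give the enantiomer drawn; if its sense of induction is the opposite, Rh2(R-NTTL)4 is used and nothing else changes.

**Step 1**
Reactants: 1 (E)-4-methylpent-2-enal
Product: 2 (E)-5-methylhex-3-en-1-yne
Conditions: Me3SiCHN2, n-BuLi, THF, −78 °C to rt
Reagents that add atoms: (trimethylsilyl)diazomethane C[Si](C)(C)C=[N+]=[N-]
Why: Colvin rearrangement, in which the lithiated silyldiazomethane adds to the aldehyde, loss of silanolate and N2 gives an alkylidene carbene, and a 1,2-H shift delivers the terminal alkyne, while the E alkene is untouched and no nucleophilic solvent is present that could add to the enal.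

**Step 2**
Reactants: 2 (E)-5-methylhex-3-en-1-yne
Product: 3 4-[(E)-3-methylbut-1-en-1-yl]-1-tosyl-1H-1,2,3-triazole
Conditions: TsN3, copper thiophene-2-carboxylate Cu(O2CC4H3S) (10 mol %), toluene, 0 °C to rt
Reagents that add atoms: tosyl azide Cc1ccc(cc1)S(=O)(=O)N=[N+]=[N-]
Why: Azide–alkyne cycloaddition catalysed by monovalent copper should give only the 1,4-disubstituted 1-sulfonyltriazole, the carboxylate ligand and low temperature suppressing ring opening to the ketenimine.

**Step 3**
Reactants: 4 3-methylbut-2-enal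
Product: 5 (E)-3-methylbuta-1,3-dien-1-yl acetate
Conditions: isopropenyl acetate (solvent), p-TsOH (cat.), reflux with removal of acetone; fractional distillation
Reagents that add atoms: isopropenyl acetate CC(=C)OC(C)=O
Why: Acid-catalysed dienol acetate formation (enol ester exchange) through the extended enol runs under equilibrating conditions that favour the E enol ester, and distillation removes the minor Z isomer.

**Step 4**
Reactants: 3 4-[(E)-3-methylbut-1-en-1-yl]-1-tosyl-1H-1,2,3-triazole; 5 (E)-3-methylbuta-1,3-dien-1-yl acetate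
Product: 8 (3S,4S)-4-acetoxy-3-isopropyl-6-methylcyclohepta-1,5-diene-1-carbaldehyde (i-Pr cis to OAc), via cis-divinylcyclopropane imine 6 (not isolated), via cycloheptadienyl N-tosylimine 7 (not isolated)
Conditions: Rh2(S-NTTL)4 (dirhodium tetrakis[N-(1,8-naphthaloyl)-(S)-tert-leucinate], 1 mol %), 5 (3 equiv), ClCH2CH2Cl, 70 °C; then SiO2, H2O, CH2Cl2, rt
Reagents that add atoms: water O
Why: At 70 °C triazole 3 equilibrates with its open α-diazo imine, which the divalent-rhodium carboxylate dimer converts (loss of N2) into an electrophilic donor/acceptor carbene whose carbene carbon is the future C8a, flanked by the sulfonylimine acceptor (future C1) and the (E)-alkenyl donor (future C3a=C4). Concerted asynchronous [2+1] transfer to the terminal 1,1-disubstituted alkene of 5 closes the three-membered ring of 6 (new bond C8–C8a), and the cis-divinylcyclopropane then ring-expands by a [3,3]-sigmatropic shift through the endo-boat transition state, which breaks the C7–C8a cyclopropane bond, makes C4–C5 and so closes the seven-membered ring as a formal (4+3) cycloaddition. The closest known reaction type is the rhodium-catalysed tandem cyclopropanation/Cope rearrangement of vinyldiazoacetates and of 4-alkenyl-1-sulfonyl-1,2,3-triazoles with 1,3-dienes, 1-acyloxydienes included. The chiral carboxylate ligands fix the carbene face that is attacked and thereby the two quaternary cyclopropane centres, and the boat geometry transfers this chirality to C4 and C5, where isopropyl and acetoxy point outward and end up cis because both alkenes are E. Site selectivity between the two alkenes of 5 is secured by sterics and electronics, since donor/acceptor carbenes take 1,1-disubstituted termini, leave trans-1,2-disubstituted acyl-deactivated enol esters alone, and the charge building at C7 is allylic. Selectivity for the cis-divinyl isomer and against the aza-Cope channel follows from the usual placement of the unsaturated arm of the alkene next to the donor and away from the acceptor, so the imine sits trans to the acetoxyvinyl arm and only the all-carbon shift is geometrically possible, after which wet silica hydrolyses imine 7 to enal 8.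

**Step 5**
Reactants: 8 (3S,4S)-4-acetoxy-3-isopropyl-6-methylcyclohepta-1,5-diene-1-carbaldehyde
Product: 10 4β-acetoxy-3β-isopropyl-6-methyl-2α-(2-methylallyl)cyclohept-5-ene-1β-carbaldehyde, via trimethylsilyl enol ether 9 (not isolated)
Conditions: CH2=C(CH3)CH2MgCl, CuBr·SMe2 (10 mol %), Me3SiCl, DMPU, THF, −78 °C; 1 M HCl, THF, 0 °C; DBU (cat.), CH2Cl2, rt
Reagents that add atoms: 2-methylallylmagnesium chloride CC(=C)C[Mg]Cl; chlorotrimethylsilane C[Si](C)(C)Cl (atoms kept only in 9)
Why: In this copper-catalysed, chlorosilane-accelerated 1,4-addition the nucleophile should reach C3a anti to the neighbouring isopropyl group, and hydrolysis of 9 followed by base equilibration places the formyl group trans-diequatorial to the new side chain, which sets C3a and C8a.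

**Step 6**
Reactants: 10 4β-acetoxy-3β-isopropyl-6-methyl-2α-(2-methylallyl)cyclohept-5-ene-1β-carbaldehyde
Product: 11 6β-isopropyl-3-methyl-5α-(2-methylallyl)-4β-vinylcyclohept-2-en-1β-yl acetate
Conditions: Ph3PCH3Br, KHMDS, THF, −78 to 0 °C
Reagents that add atoms: methyltriphenylphosphonium bromide C[P+](c1ccccc1)(c1ccccc1)c1ccccc1.[Br-]
Why: Wittig methylenation of the aldehyde is much faster than attack on the acetate, and the α-centre is already in its more stable trans arrangement, so the basic ylide cannot erode it.

**Step 7**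
Reactants: 11 6β-isopropyl-3-methyl-5α-(2-methylallyl)-4β-vinylcyclohept-2-en-1β-yl acetate
Product: 12 4β-isopropyl-2,7-dimethyl-3,3a,4,5,8,8a-hexahydroazulen-5β-yl acetate (3a-H β and 8a-H α; trans-fused)
Conditions: second-generation Grubbs catalyst RuCl2(=CHPh)(H2IMes)(PCy3) (5 mol %), CH2Cl2 (0.005 M), reflux
Reagents that add atoms: none
Why: Ring-closing metathesis starts at the monosubstituted vinyl group and closes on the methallyl alkene, the gauche trans-diequatorial arms giving the trans-fused trisubstituted cyclopentene, while the endocyclic trisubstituted C6=C7 alkene is inert.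

**Step 8**
Reactants: 12 4β-isopropyl-2,7-dimethyl-3,3a,4,5,8,8a-hexahydroazulen-5β-yl acetate
Product: 13 4β-isopropyl-2,7-dimethyl-3,3a,4,5,8,8a-hexahydroazulen-5β-ol
Conditions: K2CO3 (cat.), MeOH, rt
Reagents that add atoms: none
Why: Base-catalysed methanolysis (transesterification) cleaves the only ester at the acyl carbon, so C5 keeps its configuration.

**Step 9**
Reactants: 13 4β-isopropyl-2,7-dimethyl-3,3a,4,5,8,8a-hexahydroazulen-5β-ol
Product: 14 6β,7β-epoxy-4β-isopropyl-2,7-dimethyl-3,3a,4,5,6,7,8,8a-octahydroazulen-5β-ol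
Conditions: VO(acac)2 (2 mol %), t-BuOOH (decane), CH2Cl2, 0 °C to rt
Reagents that add atoms: tert-butyl hydroperoxide CC(C)(C)OO
Why: In this hydroxyl-directed vanadium-catalysed epoxidation the alkoxide-bound peroxide delivers oxygen to C6=C7 on the β-face of the pseudo-axial 5-OH, which sets C6 and C7, and the C1=C2 alkene has no allylic hydroxyl group and is left alone.

**Step 10**
Reactants: 14 6β,7β-epoxy-4β-isopropyl-2,7-dimethyl-3,3a,4,5,6,7,8,8a-octahydroazulen-5β-ol
Product: 15 4β-isopropyl-2,7-dimethyl-3,3a,4,5,6,7,8,8a-octahydroazulene-5β,7β-diol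
Conditions: LiAlH4, THF, 0 °C to reflux; aqueous NaOH work-up
Reagents that add atoms: none
Why: Hydride opens the oxirane in SN2 fashion at the less substituted C6 from the α-face (trans-diaxial opening), so the C7–O bond and the 7β-OH configuration are untouched.

**Step 11**
Reactants: 15 4β-isopropyl-2,7-dimethyl-3,3a,4,5,6,7,8,8a-octahydroazulene-5β,7β-diol
Product: 16 1β,2β-epoxy-4β-isopropyl-2,7-dimethyldecahydroazulene-5β,7β-diol
Conditions: ent-Shi ketone (1,2:4,5-di-O-isopropylidene-β-L-erythro-2,3-hexodiulo-2,6-pyranose, 30 mol %), Oxone, K2CO3, Bu4NHSO4 (cat.), MeCN–CH2(OMe)2–aq. Na2B4O7/Na2EDTA buffer, 0 °C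
Reagents that add atoms: potassium peroxymonosulfate (active part of Oxone) [K+].[O-]S(=O)(=O)OO
Why: In this Shi asymmetric epoxidation the dioxirane of the L-series ketone should attack the only remaining alkene through the spiro transition state on its β-face, so C1 and C2 are set by the reagent, which is needed because the trans-fused cyclopentene has little facial bias of its own.

**Step 12**
Reactants: 16 1β,2β-epoxy-4β-isopropyl-2,7-dimethyldecahydroazulene-5β,7β-diol; 17 4-hydroxybenzoic acid
Product: 18 (1S,2R,3aR,4S,5S,7R,8aS)-1,2-epoxy-7-hydroxy-4-isopropyl-2,7-dimethyldecahydroazulen-5-yl 4-hydroxybenzoate (target)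
Conditions: PPh3, DIAD, THF, 0 °C to rt
Reagents that add atoms: none
Why: In this Mitsunobu esterification the oxyphosphonium salt of the secondary 5β-alcohol is displaced by the carboxylate from the α-face, anti to the isopropyl group, so C5 is inverted and acylated at once, while the tertiary alcohol is not activated, the syn 7β-OH cannot reach the rear of C5, and the carboxyl group, far more acidic than the phenol, is the only competent pronucleophile.

**Compound list**

1 | (E)-4-methylpent-2-enal | CC(C)/C=C/C=O | starting material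
2 | (E)-5-methylhex-3-en-1-yne | CC(C)/C=C/C#C | intermediate
3 | 4-[(E)-3-methylbut-1-en-1-yl]-1-tosyl-1H-1,2,3-triazole | CC(C)/C=C/c1cn(S(=O)(=O)c2ccc(C)cc2)nn1 | intermediate
4 | 3-methylbut-2-enal | CC(C)=CC=O | starting material
5 | (E)-3-methylbuta-1,3-dien-1-yl acetate | C=C(C)/C=C/OC(C)=O | intermediate
6 | N-tosylimine of 2-[(E)-2-acetoxyvinyl]-2-methyl-1-[(E)-3-methylbut-1-enyl]cyclopropane-1-carbaldehyde, alkenyl arms cis | CC(C)/C=C/[C@]1(C=NS(=O)(=O)c2ccc(C)cc2)C[C@]1(C)/C=C/OC(C)=O | intermediate
7 | N-tosylimine of enal 8 | CC(C)[C@H]1C=C(C=NS(=O)(=O)c2ccc(C)cc2)CC(C)=C[C@H]1OC(C)=O | intermediate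
8 | (3S,4S)-4-acetoxy-3-isopropyl-6-methylcyclohepta-1,5-diene-1-carbaldehyde | CC(C)[C@H]1C=C(C=O)CC(C)=C[C@H]1OC(C)=O | intermediate
9 | trimethylsilyl enol ether of aldehyde 10 | CC(C)[C@H]1[C@H](CC(C)=C)C(=CO[Si](C)(C)C)CC(C)=C[C@H]1OC(C)=O | intermediate
10 | 4β-acetoxy-3β-isopropyl-6-methyl-2α-(2-methylallyl)cyclohept-5-ene-1β-carbaldehyde | CC(C)[C@H]1[C@H](CC(C)=C)[C@@H](C=O)CC(C)=C[C@H]1OC(C)=O | intermediate
11 | 6β-isopropyl-3-methyl-5α-(2-methylallyl)-4β-vinylcyclohept-2-en-1β-yl acetate | CC(C)[C@H]1[C@H](CC(C)=C)[C@@H](C=C)CC(C)=C[C@H]1OC(C)=O | intermediate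
12 | 4β-isopropyl-2,7-dimethyl-3,3a,4,5,8,8a-hexahydroazulen-5β-yl acetate, trans-fused | CC(C)[C@H]1[C@@H]2CC(C)=C[C@H]2CC(C)=C[C@H]1OC(C)=O | intermediate
13 | 4β-isopropyl-2,7-dimethyl-3,3a,4,5,8,8a-hexahydroazulen-5β-ol | CC(C)[C@H]1[C@@H]2CC(C)=C[C@H]2CC(C)=C[C@H]1O | intermediate
14 | 6β,7β-epoxy-4β-isopropyl-2,7-dimethyl-3,3a,4,5,6,7,8,8a-octahydroazulen-5β-ol | CC(C)[C@H]1[C@@H]2CC(C)=C[C@H]2C[C@@]3(C)O[C@H]3[C@H]1O | intermediate
15 | 4β-isopropyl-2,7-dimethyl-3,3a,4,5,6,7,8,8a-octahydroazulene-5β,7β-diol | CC(C)[C@H]1[C@@H]2CC(C)=C[C@H]2C[C@@](C)(O)C[C@H]1O | intermediate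
16 | 1β,2β-epoxy-4β-isopropyl-2,7-dimethyldecahydroazulene-5β,7β-diol | CC(C)[C@H]1[C@@H]2C[C@@]3(C)O[C@H]3[C@H]2C[C@@](C)(O)C[C@H]1O | intermediate
17 | 4-hydroxybenzoic acid | OC(=O)c1ccc(O)cc1 | starting material
18 | (1S,2R,3aR,4S,5S,7R,8aS)-1,2-epoxy-7-hydroxy-4-isopropyl-2,7-dimethyldecahydroazulen-5-yl 4-hydroxybenzoate | CC(C)[C@H]1[C@@H]2C[C@@]3(C)O[C@H]3[C@H]2C[C@@](C)(O)C[C@@H]1OC(=O)c1ccc(O)cc1 | target

Total step count: 12. Longest linear sequence: 11 steps (1, 2, 4–12).

**Steps most likely to fail**

1. **Step 12.** The axial oxyphosphonium group may be lost by elimination toward C4 or C6, or the hindered alcohol may be acylated with retention instead of being displaced.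
   - The fallback sets out from 16 and comes back at 18. It replaces substitution by a redox inversion.
   - Buffered Dess–Martin periodinane oxidises the secondary alcohol to β-hydroxy ketone F1.
   - Me4NBH(OAc)3 (MeCN–AcOH, −30 °C, hydroxyl-directed Evans–Saksena reduction) binds to the 7β-OH and delivers hydride to the β-face of C5. This gives the anti diol with the 5α-alcohol, F2.
   - Steglich acylation of the equatorial secondary alcohol with 4-acetoxybenzoic acid (EDC, DMAP) gives the acetoxybenzoate F3.
   - Brief K2CO3/MeOH at 0 °C removes only the aryl acetate and gives 18.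

2. **Step 5.** The allylic organometal may add 1,2 to the formyl group, or the allylcopper species may displace the allylic acetate in SN2' fashion.
   - The fallback sets out from 8 and comes back at 13. It turns the 1,2-addition into the productive path.
   - Excess 2-methylallylmagnesium chloride (THF, −78 °C to 0 °C) adds to the aldehyde and strips the acetate. This gives the dienediol F4, whose carbinol epimers are of no consequence.
   - KH and 18-crown-6 (THF) trigger the anionic oxy-Cope rearrangement, which carries the methallyl unit to C3a on the face anti to the isopropyl group.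
   - After protonation and equilibration this gives the trans hydroxy aldehyde F5.
   - Wittig methylenation gives the hydroxy triene F6, and ring-closing metathesis with the second-generation Grubbs catalyst gives 13 directly.

3. **Step 4.** The imino carbene may be diverted by attack of the sulfonylimine nitrogen (nitrogen heterocycles). Alternatively, the cyclopropanation may place the methyl group rather than the acetoxyvinyl arm next to the alkenyl donor, so that no rearrangement follows.
   - The fallback sets out from 5 and comes back at 8. It uses the classical ester-stabilised vinylcarbene.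
   - 3-Methylbutanal and malonic acid (Et3N, reflux, decarboxylative deconjugating Knoevenagel condensation) give (E)-5-methylhex-3-enoic acid F7.
   - MeOH with catalytic H2SO4 gives the methyl ester F8.
   - Diazo transfer (4-acetamidobenzenesulfonyl azide, DBU, MeCN) gives methyl (E)-2-diazo-5-methylhex-3-enoate F9.
   - Rh2(R-DOSP)4 (dirhodium tetrakis[(R)-N-(4-dodecylphenylsulfonyl)prolinate]) in hexanes with 5 gives the cycloheptadiene ester F11 through the divinylcyclopropane ester F10.
   - Excess i-Bu2AlH (CH2Cl2, −78 °C) reduces both esters to the diol F12.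
   - TEMPO/PhI(OAc)2 oxidises only the primary allylic alcohol to the hydroxy enal F13.
   - Ac2O/pyridine returns 8.

**Further compounds**

F1 | step 12 | 1β,2β-epoxy-7β-hydroxy-4β-isopropyl-2,7-dimethyloctahydroazulen-5(1H)-one | CC(C)[C@H]1[C@@H]2C[C@@]3(C)O[C@H]3[C@H]2C[C@@](C)(O)CC1=O
F2 | step 12 | 1β,2β-epoxy-4β-isopropyl-2,7-dimethyldecahydroazulene-5α,7β-diol | CC(C)[C@H]1[C@@H]2C[C@@]3(C)O[C@H]3[C@H]2C[C@@](C)(O)C[C@@H]1O
F3 | step 12 | 4-acetoxybenzoate of F2 at C5 | CC(C)[C@H]1[C@@H]2C[C@@]3(C)O[C@H]3[C@H]2C[C@@](C)(O)C[C@@H]1OC(=O)c1ccc(OC(C)=O)cc1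
F4 | step 5 | 4-(1-hydroxy-3-methylbut-3-enyl)-6β-isopropyl-3... dienediol (cyclohepta-2,4... numbering as in 8: 1-(1-hydroxy-3-methylbut-3-enyl)-3β-isopropyl-6-methylcyclohepta-1,5-dien-4β-ol) | CC(C)[C@H]1C=C(C(O)CC(C)=C)CC(C)=C[C@H]1O
F5 | step 5 | 4β-hydroxy-3β-isopropyl-6-methyl-2α-(2-methylallyl)cyclohept-5-ene-1β-carbaldehyde | CC(C)[C@H]1[C@H](CC(C)=C)[C@@H](C=O)CC(C)=C[C@H]1O
F6 | step 5 | 6β-isopropyl-3-methyl-5α-(2-methylallyl)-4β-vinylcyclohept-2-en-1β-ol | CC(C)[C@H]1[C@H](CC(C)=C)[C@@H](C=C)CC(C)=C[C@H]1O
F7 | step 4 | (E)-5-methylhex-3-enoic acid | CC(C)/C=C/CC(=O)O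
F8 | step 4 | methyl (E)-5-methylhex-3-enoate | CC(C)/C=C/CC(=O)OC
F9 | step 4 | methyl (E)-2-diazo-5-methylhex-3-enoate | CC(C)/C=C/C(=[N+]=[N-])C(=O)OC
F10 | step 4 | methyl 2-[(E)-2-acetoxyvinyl]-2-methyl-1-[(E)-3-methylbut-1-enyl]cyclopropane-1-carboxylate, alkenyl arms cis | CC(C)/C=C/[C@]1(C(=O)OC)C[C@]1(C)/C=C/OC(C)=O
F11 | step 4 | methyl (3S,4S)-4-acetoxy-3-isopropyl-6-methylcyclohepta-1,5-diene-1-carboxylate | CC(C)[C@H]1C=C(C(=O)OC)CC(C)=C[C@H]1OC(C)=O
F12 | step 4 | 1-(hydroxymethyl)-3β-isopropyl-6-methylcyclohepta-1,5-dien-4β-ol | CC(C)[C@H]1C=C(CO)CC(C)=C[C@H]1O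
F13 | step 4 | 4β-hydroxy-3β-isopropyl-6-methylcyclohepta-1,5-diene-1-carbaldehyde | CC(C)[C@H]1C=C(C=O)CC(C)=C[C@H]1O
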